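## Plan

1. Numbering used throughout (bicyclo[3.2.1]octane): C1 prenyl bridgehead, C2 C=O, C3 acyl-bearing carbon, C4 enol carbon, C5 methyl bridgehead, C6 CH bearing CMe2OH, C7 CH2, C8 bridging C=O.
2. Cuts, in retrosynthetic order: the exocyclic C3–acyl bond; then C1–C8 and C4–C5 together, which opens both rings to one chain; then the C4 activating group and the prenyl alkene (from allyl); last, C2 and C8 are rejoined into the ring of (R)-carvone.
3. Enabling feature: ring C1–C2–C3–C4–C5–C8 is a 1,3,5-tricarbonyl ring in which C1 and C5 are enolisable α-carbons and C8 and C4 are acyl-level carbons. The hydroxyl oxygen on the C6 side chain is γ to C8, so C8 is stored as a γ-lactone (temporary ring whose leaving group is the target's own OH). C4 is stored as a ketene dithioacetal, which activates C4 and blocks C3 and is removed by hydrolysis.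
4. Forward: the carvone ring carries C6; methyl and allyl are added, the ring is cut at the enol double bond of the former ketone to a keto lactone, and one base treatment closes the five-membered ring (C1–C8) and then the six-membered ring (C4–C5). Hydrolysis and C3-acylation finish.
5. Stereochemistry: C6 is C5 of (R)-carvone; C1 and C5 are set in the cascade under control of C6 (three-carbon bridge anti to the hydroxypropyl group); the side-chain centre comes from (R)-2-methylbutanoic acid; all other centres made on the way are erased by enolisation.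

Key step: step 7

Assumption: the target is one of a set of interconverting chelated enol tautomers and the route delivers that set; (R)-2-methylbutanoic acid is taken to be available as a single enantiomer.

## Route

Step 1
Reactants: 1 (R)-(−)-carvone
Product: 2 (5R)-2,6-dimethyl-5-(prop-1-en-2-yl)cyclohex-2-en-1-one (C6 epimers)
Conditions: LiN(i-Pr)2, THF, −78 °C; MeI, −78 → 0 °C
Reagents that add atoms: iodomethane, CI
Why: Kinetic deprotonation at the α'-methylene (C6) gives the cross-conjugated lithium dienolate, whose C-methylation (enolate alkylation) should occur mainly anti to the isopropenyl group; the C6 configuration is irrelevant because this carbon (future C5) is enolised again in step 7.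

Step 2
Reactants: 2 (5R)-2,6-dimethyl-5-(prop-1-en-2-yl)cyclohex-2-en-1-one
Product: 3 (5R)-5-(2-hydroxypropan-2-yl)-2,6-dimethylcyclohex-2-en-1-one (C6 epimers)
Conditions: 50% aq. H2SO4, 0 °C; NaHCO3 work-up
Reagents that add atoms: water, O
Why: Markovnikov acid-catalysed hydration of the electron-rich 1,1-disubstituted alkene through the tertiary cation, at a temperature that leaves the electron-poor enone alkene and the C5 stereocentre untouched, installs the tertiary alcohol that later becomes the lactone oxygen.

Step 3
Reactants: 3 (5R)-5-(2-hydroxypropan-2-yl)-2,6-dimethylcyclohex-2-en-1-one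
Product: 4 trimethyl{[(5R)-2,6-dimethyl-3-(prop-2-en-1-yl)-5-{2-[(trimethylsilyl)oxy]propan-2-yl}cyclohex-1-en-1-yl]oxy}silane (C3 and C6 epimers)
Conditions: CH2=CHCH2MgBr (2.6 equiv), CuBr·SMe2 (20 mol %), Me3SiCl (4 equiv), THF, −78 → −40 °C; Et3N, pentane work-up
Reagents that add atoms: allylmagnesium bromide, C=CC[Mg]Br; chlorotrimethylsilane, C[Si](C)(C)Cl
Why: Copper-catalysed, Me3SiCl-accelerated conjugate addition of the allyl Grignard reagent (expected anti to the C5 substituent, though this centre is later enolised) with in situ O-silylation gives the tetrasubstituted silyl enol ether regiospecifically; the first equivalent of Grignard reagent deprotonates the tertiary alcohol, which is silylated as well.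

Step 4
Reactants: 4 bis-silylated enol ether
Product: 6 (4R)-4-(2-acetylpent-4-en-1-yl)-3,5,5-trimethyloxolan-2-one, via silyl keto ester 5 (not isolated)
Conditions: O3 (1.0 equiv, titrated solution), CH2Cl2, −78 °C; Me2S; then TsOH·H2O (cat.), CH2Cl2, 25 °C
Reagents that add atoms: ozone, [O-][O+]=O
Why: Ozonolysis of the electron-rich tetrasubstituted silyl enol ether, which should react far faster than the terminal alkene when one equivalent of ozone is dosed, cuts the ring C1–C2 bond of 4 into a methyl ketone and a silyl ester; acid then removes both silyl groups and the γ-hydroxy acid lactonises, with no stereocentre touched.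

Step 5
Reactants: 6 (4R)-4-(2-acetylpent-4-en-1-yl)-3,5,5-trimethyloxolan-2-one
Product: 7 (4R)-4-(2-acetyl-5-methylhex-4-en-1-yl)-3,5,5-trimethyloxolan-2-one
Conditions: 2-methylbut-2-ene (excess), second-generation Grubbs catalyst RuCl2(=CHPh)(PCy3)(H2IMes) (5 mol %), CH2Cl2, 40 °C
Reagents that add atoms: 2-methylbut-2-ene, CC=C(C)C
Why: Olefin cross-metathesis of the monosubstituted alkene with excess 2-methylbut-2-ene converts allyl into prenyl with loss of propene; ketone and lactone are inert to the ruthenium carbene.

Step 6
Reactants: 7 (4R)-4-(2-acetyl-5-methylhex-4-en-1-yl)-3,5,5-trimethyloxolan-2-one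
Product: 9 (4R)-4-{2-[3,3-bis(methylsulfanyl)prop-2-enoyl]-5-methylhex-4-en-1-yl}-3,5,5-trimethyloxolan-2-one, via lithium dithiocarboxylate 8 (not isolated)
Conditions: LiN(i-Pr)2 (1.05 equiv), THF, −78 °C; CS2 (1.05 equiv); LiN(i-Pr)2 (1.05 equiv); MeI (2.5 equiv), −78 → 0 °C
Reagents that add atoms: carbon disulfide, S=C=S; iodomethane, CI
Why: At −78 °C the amide base removes a proton from the ketone CH3 (kinetically preferred over the hindered tertiary α-CH and over the lactone), the enolate adds to CS2, and a second deprotonation with double S-methylation gives the α-oxo ketene dithioacetal; the low temperature keeps the more substituted enolate, which would open the lactone, from forming before step 7.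

Step 7
Reactants: 9 (4R)-4-{2-[3,3-bis(methylsulfanyl)prop-2-enoyl]-5-methylhex-4-en-1-yl}-3,5,5-trimethyloxolan-2-one
Product: 11 (1S,5S,6R)-6-(2-hydroxypropan-2-yl)-5-methyl-1-(3-methylbut-2-en-1-yl)-4-(methylsulfanyl)bicyclo[3.2.1]oct-3-ene-2,8-dione, via cyclopentanone alkoxide 10 (not isolated)
Conditions: KOt-Bu (2.5 equiv), THF/t-BuOH (10:1), 0 → 25 °C; aq. NH4Cl
Reagents that add atoms: none
Why: KOt-Bu reversibly forms the enolate at the prenyl-bearing ketone α-carbon (future C1; the other α-position, future C3, is a vinylic CH of the ketene dithioacetal and cannot be enolised), and this carbon attacks the lactone carbonyl (future C8) in a 5-(enolexo)-exo-trig Claisen acylation whose tetrahedral intermediate collapses with loss of the tertiary alkoxide, closing the cyclopentanone and freeing the hydroxypropyl oxygen (10). The new ketone has one α-hydrogen, at future C5, and its enolate adds to the bis(methylsulfanyl) carbon (future C4) in a 6-(enolendo)-endo-trig conjugate addition and then expels methanethiolate, which closes the six-membered ring irreversibly. The closest known reaction types are the Dieckmann-type acylation of ketone enolates by lactones and the addition–elimination of enolates on α-oxo ketene dithioacetals. C1 is set in the reversible first closure and C5 in the second, which can only bridge cis across the cyclopentanone; both are controlled by C6, because the acyl arm must reach C5 on the face anti to the adjacent bulky 2-oxidopropan-2-yl group, and the C1 epimer that cannot do so returns through retro-Claisen opening. The step needs C- rather than O-attack of the C5 enolate and reaction through the C1 enolate rather than the lactone enolate: the soft, thiolate-releasing acceptor favours carbon attack, and the lactone enolate has no productive partner and re-equilibrates under the alkoxide conditions.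

Step 8
Reactants: 11 bicyclic vinylogous thioester
Product: 12 (1S,5R,6R)-6-(2-hydroxypropan-2-yl)-5-methyl-1-(3-methylbut-2-en-1-yl)bicyclo[3.2.1]octane-2,4,8-trione (enolised)
Conditions: LiOH (5 equiv), THF/H2O (3:1), 50 °C; then 1 M HCl to pH 2
Reagents that add atoms: water (as hydroxide), O
Why: Hydroxide adds to C4 of the vinylogous thioester and expels methanethiolate (addition–elimination hydrolysis) to give the enolate of the 2,4-dione, which is released on acidification; the exo hydroxypropyl group cannot reach C4, so no cyclic enol ether should form.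

Step 9
Reactants: 12 bicyclic trione; 13 (2R)-2-methylbutanoic acid
Product: 15 (1R,5R,6R)-4-hydroxy-6-(2-hydroxypropan-2-yl)-5-methyl-1-(3-methylbut-2-en-1-yl)-3-[(2R)-2-methylbutanoyl]bicyclo[3.2.1]oct-3-ene-2,8-dione, via enol ester 14 (not isolated)
Conditions: DCC, DMAP (1.2 equiv), CH2Cl2, 0 → 25 °C
Reagents that add atoms: none
Why: Steglich O-acylation of the enolised dione by the carbodiimide-activated acid gives enol ester 14, and DMAP then moves the acyl group from oxygen to C3 (1,3-acyl migration driven by formation of the chelated, strongly acidic triketone); the hindered tertiary alcohol should not be acylated and the α-stereocentre of the acid should not epimerise under these conditions.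

## Compound list

1 | (R)-(−)-carvone, (5R)-2-methyl-5-(prop-1-en-2-yl)cyclohex-2-en-1-one | CC1=CC[C@H](CC1=O)C(C)=C | starting material
2 | (5R)-2,6-dimethyl-5-(prop-1-en-2-yl)cyclohex-2-en-1-one (C6 epimers) | CC1=CC[C@H](C(C)C1=O)C(C)=C | intermediate
3 | (5R)-5-(2-hydroxypropan-2-yl)-2,6-dimethylcyclohex-2-en-1-one (C6 epimers) | CC1=CC[C@H](C(C)C1=O)C(C)(C)O | intermediate
4 | trimethyl{[(5R)-2,6-dimethyl-3-(prop-2-en-1-yl)-5-{2-[(trimethylsilyl)oxy]propan-2-yl}cyclohex-1-en-1-yl]oxy}silane (C3 and C6 epimers) | CC1=C(O[Si](C)(C)C)C(C)[C@@H](CC1CC=C)C(C)(C)O[Si](C)(C)C | intermediate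
5 | trimethylsilyl (3R)-5-acetyl-2-methyl-3-{2-[(trimethylsilyl)oxy]propan-2-yl}oct-7-enoate (C2 and C5 epimers) | CC(=O)C(CC=C)C[C@H](C(C)C(=O)O[Si](C)(C)C)C(C)(C)O[Si](C)(C)C | intermediate (not isolated)
6 | (4R)-4-(2-acetylpent-4-en-1-yl)-3,5,5-trimethyloxolan-2-one (epimers at C3 and at the acetyl-bearing carbon) | CC(=O)C(CC=C)C[C@@H]1C(C)C(=O)OC1(C)C | intermediate
7 | (4R)-4-(2-acetyl-5-methylhex-4-en-1-yl)-3,5,5-trimethyloxolan-2-one (same epimers) | CC(=O)C(CC=C(C)C)C[C@@H]1C(C)C(=O)OC1(C)C | intermediate
8 | lithium 7-methyl-3-oxo-4-{[(3R)-2,2,4-trimethyl-5-oxooxolan-3-yl]methyl}oct-6-enedithioate | [Li+].[S-]C(=S)CC(=O)C(CC=C(C)C)C[C@@H]1C(C)C(=O)OC1(C)C | intermediate (not isolated)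
9 | (4R)-4-{2-[3,3-bis(methylsulfanyl)prop-2-enoyl]-5-methylhex-4-en-1-yl}-3,5,5-trimethyloxolan-2-one | CSC(SC)=CC(=O)C(CC=C(C)C)C[C@@H]1C(C)C(=O)OC1(C)C | intermediate
10 | potassium alkoxide of (2R,4R)-2-[3,3-bis(methylsulfanyl)prop-2-enoyl]-4-(2-hydroxypropan-2-yl)-5-methyl-2-(3-methylbut-2-en-1-yl)cyclopentan-1-one (C5 epimers) | [K+].CC1C(=O)[C@@](CC=C(C)C)(C[C@H]1C(C)(C)[O-])C(=O)C=C(SC)SC | intermediate (not isolated)
11 | (1S,5S,6R)-6-(2-hydroxypropan-2-yl)-5-methyl-1-(3-methylbut-2-en-1-yl)-4-(methylsulfanyl)bicyclo[3.2.1]oct-3-ene-2,8-dione | C1=C(SC)[C@]2(C)C(=O)[C@@](CC=C(C)C)(C[C@H]2C(C)(C)O)C1=O | intermediate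
12 | (1S,5R,6R)-6-(2-hydroxypropan-2-yl)-5-methyl-1-(3-methylbut-2-en-1-yl)bicyclo[3.2.1]octane-2,4,8-trione, drawn as its C4 enol | C1=C(O)[C@]2(C)C(=O)[C@@](CC=C(C)C)(C[C@H]2C(C)(C)O)C1=O | intermediate
13 | (2R)-2-methylbutanoic acid | CC[C@@H](C)C(O)=O | starting material
14 | enol ester of 12, acylated on the C4 enol oxygen with the (2R)-2-methylbutanoyl group | C1=C(OC(=O)[C@H](C)CC)[C@]2(C)C(=O)[C@@](CC=C(C)C)(C[C@H]2C(C)(C)O)C1=O | intermediate (not isolated)
15 | (1R,5R,6R)-4-hydroxy-6-(2-hydroxypropan-2-yl)-5-methyl-1-(3-methylbut-2-en-1-yl)-3-[(2R)-2-methylbutanoyl]bicyclo[3.2.1]oct-3-ene-2,8-dione | CC[C@@H](C)C(=O)C1=C(O)[C@]2(C)C(=O)[C@@](CC=C(C)C)(C[C@H]2C(C)(C)O)C1=O | target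

## Count and risks

Total step count: 9. Longest linear sequence: 9 steps, from (R)-carvone.

Step 7 (key step). What may go wrong: after the lactone has opened, the C5 enolate may close through oxygen instead of carbon, or the diketone intermediate may be drained by retro-Claisen loss of the acyl arm before the second ring closes. Fallback, setting out from 7 and coming back at 12: the two bond formations are separated and the six-membered ring is closed as a Dieckmann condensation with an enolisable product. Treatment of 7 with KOt-Bu in THF should give only the first Claisen closure, (4R)-2-acetyl-4-(2-hydroxypropan-2-yl)-5-methyl-2-(3-methylbut-2-en-1-yl)cyclopentan-1-one F1. NaH and dimethyl carbonate in THF at reflux would then carbomethoxylate the acetyl methyl group to the β-keto ester F2, whose ring enolate at C5 should close onto the ester in the same flask. The enolate of the trione is the thermodynamic sink, and acidic work-up would give 12, bypassing 9 and 11.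

Step 6. What may go wrong: equilibration to the more substituted enolate with premature lactone opening, or incomplete second deprotonation that stops at the mono-methylated dithioester. Fallback, setting out from 7 and coming back at 9: the dithioacetal carbon is introduced as an electrophile onto a neutral enol derivative. LiN(i-Pr)2 with Me3SiCl present (in situ quench, THF, −78 °C) should give the kinetic trimethylsilyl enol ether F3. Tris(methylsulfanyl)methylium tetrafluoroborate in CH2Cl2 would alkylate it at the terminal carbon to the β-keto trithioorthoester F4. Et3N would then eliminate methanethiol to give 9.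

Step 3. What may go wrong: 1,2-addition of the allyl nucleophile to the ketone in competition with conjugate addition. Fallback, setting out from 3 and coming back at 4: the 1,2-adduct is made on purpose and rearranged. Allylmagnesium bromide in THF at −78 °C should add to the carbonyl of 3 to give the diol (5R)-5-(2-hydroxypropan-2-yl)-2,6-dimethyl-1-(prop-2-en-1-yl)cyclohex-2-en-1-ol F5. KH and 18-crown-6 in THF would trigger the anionic oxy-Cope rearrangement of the 1,5-dienyl alkoxide, which moves the allyl group to C3 and leaves the same regiodefined enolate. Quenching with Me3SiCl silylates both oxygens and returns 4.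

## Further compounds

F1 | step 7 | (4R)-2-acetyl-4-(2-hydroxypropan-2-yl)-5-methyl-2-(3-methylbut-2-en-1-yl)cyclopentan-1-one (C2 and C5 epimers) | CC1C(=O)C(CC=C(C)C)(C[C@H]1C(C)(C)O)C(C)=O
F2 | step 7 | methyl 3-[(4R)-4-(2-hydroxypropan-2-yl)-3-methyl-1-(3-methylbut-2-en-1-yl)-2-oxocyclopentyl]-3-oxopropanoate | CC1C(=O)C(CC=C(C)C)(C[C@H]1C(C)(C)O)C(=O)CC(=O)OC
F3 | step 6 | (4R)-3,5,5-trimethyl-4-{5-methyl-2-[1-(trimethylsilyloxy)ethenyl]hex-4-en-1-yl}oxolan-2-one | C=C(O[Si](C)(C)C)C(CC=C(C)C)C[C@@H]1C(C)C(=O)OC1(C)C
F4 | step 6 | (4R)-3,5,5-trimethyl-4-{5-methyl-2-[3,3,3-tris(methylsulfanyl)propanoyl]hex-4-en-1-yl}oxolan-2-one | CSC(SC)(SC)CC(=O)C(CC=C(C)C)C[C@@H]1C(C)C(=O)OC1(C)C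
F5 | step 3 | (5R)-5-(2-hydroxypropan-2-yl)-2,6-dimethyl-1-(prop-2-en-1-yl)cyclohex-2-en-1-ol (C1 and C6 epimers) | CC1=CC[C@H](C(C)C1(O)CC=C)C(C)(C)O
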